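3.64 h was the time constant of the hidden pool in the cedar run, the pool being whatever was neither substrate nor target, followed from 0.667 h to 2.50 h. Over the same span the maple run gave 1.75 h, so cedar was twice as slow on the same partner charge.

| setting | maple | cedar | south-west | north-west |
|---|---|---|---|---|
| substrate | 21 mM | 38 mM | 47 mM | 30 mM |
| partner | 70.5 mM | 70.5 mM | 70.5 mM | 70.5 mM |
| remark | run made earlier | run made earlier |  |  |
| time |  |  | 2.5 h | 1.2 h |

| run | time / h | target / % | substrate / % |
|---|---|---|---|
| maple | 0.200 | 8.3 | 30.5 |
| maple | 0.417 | 23.5 | 12.3 |
| maple | 0.667 | 38.3 | 6.4 |
| maple | 1.33 | 60.7 | 2.2 |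
| maple | 2.50 | 78.8 | 1.8 |
| cedar | 0.200 | 4.4 | 35.0 |
| cedar | 0.667 | 27.9 | 11.2 |
| cedar | 1.33 | 41.7 | 7.1 |
| cedar | 2.00 | 54.1 | 6.5 |
| cedar | 2.50 | 57.8 | 5.4 |

(readings scatter by 1 percentage point)

* which one finishes higher in amount of target, in percent of the substrate charged ("neither" within 2 percentage points) (south-west / north-west / neither)
* amount of target at the end, in percent of the substrate charged, south-west
* amount of target at the end, in percent of the substrate charged, north-west

- the numbers in the tables scatter with a standard deviation of 1 percentage point
- a reading or a percentage of target counts all its forms, free or not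

I supposed that the pool empties at a rate proportional to the partner present. If each substrate taken cost one partner, the mean partner over that span was 50.4 mM in maple and 35.7 mM in cedar, a ratio of 1.41, too small against the 2.08 of the time constants. So I charged a second partner for each target formed. The means became 38.1 mM and 19.4 mM, a ratio of 1.96, which came close. This gave my partner constant, the reciprocal time constant per unit of mean partner, a pseudo-first-order reading averaged over both runs: 0.00406 M⁻¹ s⁻¹.

But partner falls along a curve, and a mean may hide that. I tried it on cedar from time zero, a weak test because cedar had gone into the constant, taking the charge less one partner per substrate and half the final target per substrate: the reckoning returned 54.4% against the reading 57.8%, low by 3.4 percentage points.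

In this reckoning target sets its own mean partner, so I iterated from half. North-west returned 43.9%, then 44.8%. South-west swung between 34.9% and 42.8%, so I took their mean, 38.8%. Both may read low, as cedar did, but a shared error cancels in the gap of 6 points, which is more than the margin, so I committed to north-west.

The forecast gave 46% for south-west and 47% for north-west, hence neither, saying “The two values are close”, and there my reckoning differed.

North-west finished higher, 49.2% against 43.9% for south-west.

    substrate + partner ⇌ intermediate A (K = 630 M⁻¹, k = 0.0270 M⁻¹ s⁻¹)
    partner + intermediate A → intermediate B (k = 8.70 × 10⁻⁴ M⁻¹ s⁻¹)
    intermediate B → side product (k = 5.70 × 10⁻⁴ s⁻¹)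
    partner + intermediate A ⇌ intermediate C (K = 5.10 M⁻¹, k = 0.0130 M⁻¹ s⁻¹)
    intermediate C → target (k = 0.00330 s⁻¹)
    partner + target ⇌ idle adduct, settled at all times (K = 8.20 M⁻¹)

At its end north-west had 31.7% of its partner charge left unbound, south-west 6.70% of its own. With its finished amounts, north-west's mean partner comes to 34.4 mM, a time constant of 1.99 h. The neighbouring flask, north-west with 75 mM of substrate, has by its own finished amounts a mean partner of 10.8 mM, a time constant of 6.34 h, and so reckons to 17.3%; it stood at 16.3%.

(The earlier runs and the new flask are simulated with constants of no real substance; noise was put on by code.)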